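The 14-membered ring is disconnected at C9–C10, the doubly allylic head-to-tail junction between the C7=C8 and C11=C12 olefins. An open-chain (3E,7Z,11E)-triene carrying a phenylsulfonyl group on C10 and an allylic bromide on C9 is closed by intramolecular alkylation of the sulfonyl-stabilised allyl anion. This single operation forms the ring with all three trisubstituted olefins already fixed, and the sulfone is afterwards removed regioselectively by palladium-catalysed hydride transfer. The C1 stereocentre and both ring arms come from (1S,2S,4R)-limonene-1,2-diol by side-chain prenylation and glycol cleavage; two Horner–Wadsworth–Emmons olefinations add C4–C9 and C10–C11.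

Key step: step 12

Numbering used below: ring C1 (stereocentre), C2, C3=C4 (C4 carries the hydroxymethyl carbon), C5, C6, C7=C8 (methyl on C8), C9, C10, C11=C12 (methyl on C12), C13, C14; side chain C15(=CH2)–C16–C17–C18=C19Me2.
Assumption: compounds 1, 3, 8, 10 and 16 are taken as commercial; 1 is the diol derived from (R)-limonene, whose ring stereocentre becomes C1 (R) of the target.

Step 1
Reactants: 1 (1S,2S,4R)-limonene-1,2-diol
Product: 2 (3aS,5R,7aS)-2,2,7a-trimethyl-5-(prop-1-en-2-yl)hexahydro-1,3-benzodioxole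
Conditions: 2-methoxypropene, PPTS (cat.), CH2Cl2, 0 °C to rt
Reagents that add atoms: 2-methoxypropene, COC(C)=C
Why: Acid-catalysed acetonide formation (transacetalisation with an enol ether) on the trans-diol, after ring flip to the diequatorial conformer, masks the former ring olefin as a base-stable group and leaves the three stereocentres untouched.

Step 2
Reactants: 2 (3aS,5R,7aS)-2,2,7a-trimethyl-5-(prop-1-en-2-yl)hexahydro-1,3-benzodioxole; 3 prenyl bromide
Product: 5 (3aS,5R,7aS)-2,2,7a-trimethyl-5-(6-methylhepta-1,5-dien-2-yl)hexahydro-1,3-benzodioxole, via allyllithium 4 (not isolated)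
Conditions: n-BuLi, TMEDA, hexane, rt; then 3, THF, −78 °C to rt
Reagents that add atoms: none
Why: Allylic lithiation of the isopropenyl methyl group (the derived 2-substituted allyl anion has two equivalent CH2 termini) followed by SN2 alkylation with the primary allylic bromide is the known entry from limonene to the β-bisabolene side chain, and the C–H at the stereocentre is not removed.

Step 3
Reactants: 5 (3aS,5R,7aS)-2,2,7a-trimethyl-5-(6-methylhepta-1,5-dien-2-yl)hexahydro-1,3-benzodioxole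
Product: 7 (3R)-3-(6-methylhepta-1,5-dien-2-yl)-6-oxoheptanal, via diol 6 (not isolated)
Conditions: H5IO6, THF–H2O, 0 °C to rt
Reagents that add atoms: none
Why: Periodic acid hydrolyses the strained trans-acetonide and cleaves the liberated 1,2-diol (Malaprade glycol cleavage) to the C12 methyl ketone and the C3 aldehyde, while C1 is not enolisable because it is β to the aldehyde and γ to the ketone.

Step 4
Reactants: 8 tert-butyl 5-bromopentanoate
Product: 9 [5-(tert-butoxy)-5-oxopentyl]triphenylphosphonium bromide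
Conditions: PPh3, MeCN, reflux
Reagents that add atoms: triphenylphosphine, c1ccc(cc1)P(c1ccccc1)c1ccccc1
Why: SN2 quaternisation of triphenylphosphine by a primary alkyl bromide (phosphonium salt formation) is reliable and the tert-butyl ester is inert to it.

Step 5
Reactants: 9 [5-(tert-butoxy)-5-oxopentyl]triphenylphosphonium bromide; 10 1-[(tert-butyldimethylsilyl)oxy]propan-2-one
Product: 12 tert-butyl (5Z)-7-[(tert-butyldimethylsilyl)oxy]-6-methylhept-5-enoate, via ylide 11 (not isolated)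
Conditions: KN(SiMe3)2, THF, −78 °C; then 10, −78 °C to rt
Reagents that add atoms: none
Why: The Wittig reaction of an unstabilised ylide with an α-silyloxy methyl ketone is known to place the ylide substituent cis to the oxygenated CH2 group, so it should give the (Z)-trisubstituted olefin C7=C8 with C6 cis to C9.

Step 6
Reactants: 12 tert-butyl (5Z)-7-[(tert-butyldimethylsilyl)oxy]-6-methylhept-5-enoate
Product: 14 tert-butyl (5Z)-7-[(tert-butyldimethylsilyl)oxy]-2-(diethoxyphosphoryl)-6-methylhept-5-enoate, via phosphonite 13 (not isolated)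
Conditions: LiN(i-Pr)2, THF, −78 °C; ClP(OEt)2; then H2O2 (aq), 0 °C
Reagents that add atoms: diethyl chlorophosphite, CCOP(Cl)OCC; hydrogen peroxide, OO
Why: C-phosphinylation of the ester lithium enolate by the soft trivalent phosphorus chloride followed by oxidation at phosphorus gives the α-phosphono ester (Horner–Wadsworth–Emmons reagent), racemic at a centre that step 7 destroys.

Step 7
Reactants: 7 (3R)-3-(6-methylhepta-1,5-dien-2-yl)-6-oxoheptanal; 14 tert-butyl (5Z)-7-[(tert-butyldimethylsilyl)oxy]-2-(diethoxyphosphoryl)-6-methylhept-5-enoate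
Product: 15 tert-butyl (2E,5R)-2-{(3Z)-5-[(tert-butyldimethylsilyl)oxy]-4-methylpent-3-en-1-yl}-5-(6-methylhepta-1,5-dien-2-yl)-8-oxonon-2-enoate
Conditions: NaH, THF, 0 °C to rt
Reagents that add atoms: none
Why: The Horner–Wadsworth–Emmons olefination is chemoselective for the aldehyde over the methyl ketone, and the α-alkyl phosphonate with its bulky tert-butyl ester should give mainly the (E)-enoate, in which C2 is trans to the ester carbon and cis to C5 as C3=C4 requires.

Step 8
Reactants: 15 tert-butyl (2E,5R)-2-{(3Z)-5-[(tert-butyldimethylsilyl)oxy]-4-methylpent-3-en-1-yl}-5-(6-methylhepta-1,5-dien-2-yl)-8-oxonon-2-enoate; 16 triethyl phosphonoacetate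
Product: 17 1-tert-butyl 10-ethyl (2E,5R,8E)-2-{(3Z)-5-[(tert-butyldimethylsilyl)oxy]-4-methylpent-3-en-1-yl}-8-methyl-5-(6-methylhepta-1,5-dien-2-yl)deca-2,8-dienedioate
Conditions: NaH, THF, 0 to 50 °C
Reagents that add atoms: none
Why: Horner–Wadsworth–Emmons olefination of the methyl ketone should favour the (E)-enoate (C13 trans to the ester carbon C10), and the minor (Z)-isomer is to be removed by chromatography here or after step 9.

Step 9
Reactants: 17 1-tert-butyl 10-ethyl (2E,5R,8E)-2-{(3Z)-5-[(tert-butyldimethylsilyl)oxy]-4-methylpent-3-en-1-yl}-8-methyl-5-(6-methylhepta-1,5-dien-2-yl)deca-2,8-dienedioate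
Product: 18 tert-butyl (2E,5R,8E)-2-{(3Z)-5-[(tert-butyldimethylsilyl)oxy]-4-methylpent-3-en-1-yl}-10-hydroxy-8-methyl-5-(6-methylhepta-1,5-dien-2-yl)deca-2,8-dienoate
Conditions: i-Bu2AlH (2.2 equiv), CH2Cl2, −78 °C
Reagents that add atoms: none
Why: 1,2-Reduction of the unhindered ethyl enoate by i-Bu2AlH at low temperature should be much faster than attack on the α-branched tert-butyl enoate, so only C10 is taken to the allylic alcohol.

Step 10
Reactants: 18 tert-butyl (2E,5R,8E)-2-{(3Z)-5-[(tert-butyldimethylsilyl)oxy]-4-methylpent-3-en-1-yl}-10-hydroxy-8-methyl-5-(6-methylhepta-1,5-dien-2-yl)deca-2,8-dienoate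
Product: 20 tert-butyl (2E,5R,8E)-10-(benzenesulfonyl)-2-{(3Z)-5-[(tert-butyldimethylsilyl)oxy]-4-methylpent-3-en-1-yl}-8-methyl-5-(6-methylhepta-1,5-dien-2-yl)deca-2,8-dienoate, via allylic chloride 19 (not isolated)
Conditions: MsCl, Et3N, LiCl, DMF, 0 °C; then PhSO2Na, rt
Reagents that add atoms: sodium benzenesulfinate, [Na+].[O-]S(=O)c1ccccc1; lithium chloride, [Li+].[Cl-] (its chlorine is found only in 19)
Why: Mesylation with in situ chloride displacement gives the primary allylic chloride without allylic transposition, and S-alkylation of the sulfinate (SN2) then gives the allylic sulfone with the (11E)-geometry retained.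

Step 11
Reactants: 20 tert-butyl (2E,5R,8E)-10-(benzenesulfonyl)-2-{(3Z)-5-[(tert-butyldimethylsilyl)oxy]-4-methylpent-3-en-1-yl}-8-methyl-5-(6-methylhepta-1,5-dien-2-yl)deca-2,8-dienoate
Product: 21 tert-butyl (2E,5R,8E)-10-(benzenesulfonyl)-2-[(3Z)-5-bromo-4-methylpent-3-en-1-yl]-8-methyl-5-(6-methylhepta-1,5-dien-2-yl)deca-2,8-dienoate
Conditions: Ph3PBr2, CH2Cl2, 0 °C to rt
Reagents that add atoms: triphenylphosphine dibromide, BrP(Br)(c1ccccc1)(c1ccccc1)c1ccccc1
Why: Direct conversion of the primary allylic silyl ether into the bromide through an alkoxyphosphonium ion (Appel-type SN2) runs under neutral conditions that should spare the sulfone, the tert-butyl ester and the olefin geometries.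

Step 12
Reactants: 21 tert-butyl (2E,5R,8E)-10-(benzenesulfonyl)-2-[(3Z)-5-bromo-4-methylpent-3-en-1-yl]-8-methyl-5-(6-methylhepta-1,5-dien-2-yl)deca-2,8-dienoate
Product: 22 tert-butyl (1R,3E,7Z,11E)-10-(benzenesulfonyl)-8,12-dimethyl-1-(6-methylhepta-1,5-dien-2-yl)cyclotetradeca-3,7,11-triene-4-carboxylate (C10 epimers)
Conditions: NaN(SiMe3)2 (1.1 equiv), THF, 0.002 M, −78 °C to 0 °C
Reagents that add atoms: none
Why: NaN(SiMe3)2 removes the proton at C10, which is both allylic and α to the sulfone, and the resulting sulfonyl-stabilised allyl anion displaces the primary allylic bromide at C9 in an intramolecular SN2 reaction. The closest known reaction type is the sulfone-based allyl–allyl (head-to-tail prenyl) coupling of polyprenoid synthesis, whose intramolecular form is known for 14-membered terpenoid rings. The 14-membered carbocycle is closed in the 14-exo-tet mode by C–C alkylation. The only new stereocentre, C10, is formed without control as an epimer mixture and is erased in step 14, while C1 is remote and unaffected. The step needs α- rather than γ-alkylation of the ambident anion (the sulfone holds the charge at C10), SN2 rather than SN2′ attack (primary CH2Br against the substituted C7) and ring closure rather than oligomerisation (high dilution), and neither the (7Z)- nor the (11E)-olefin can isomerise because no π-allyl metal or radical intermediate is involved.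

Step 13
Reactants: 22 tert-butyl (1R,3E,7Z,11E)-10-(benzenesulfonyl)-8,12-dimethyl-1-(6-methylhepta-1,5-dien-2-yl)cyclotetradeca-3,7,11-triene-4-carboxylate
Product: 23 [(1R,3E,7Z,11E)-10-(benzenesulfonyl)-8,12-dimethyl-1-(6-methylhepta-1,5-dien-2-yl)cyclotetradeca-3,7,11-trien-4-yl]methanol (C10 epimers)
Conditions: i-Bu2AlH (3 equiv), CH2Cl2, −78 to 0 °C
Reagents that add atoms: none
Why: i-Bu2AlH reduces the α,β-unsaturated tert-butyl ester to the allylic alcohol by 1,2-reduction, and the sulfone and the isolated olefins are inert to it.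

Step 14
Reactants: 23 [(1R,3E,7Z,11E)-10-(benzenesulfonyl)-8,12-dimethyl-1-(6-methylhepta-1,5-dien-2-yl)cyclotetradeca-3,7,11-trien-4-yl]methanol
Product: 24 [(1R,3E,7Z,11E)-8,12-dimethyl-1-(6-methylhepta-1,5-dien-2-yl)cyclotetradeca-3,7,11-trien-4-yl]methanol (target CNP0217603.1)
Conditions: PdCl2(dppp) (5 mol %), LiBHEt3 (3 equiv), THF, 0 °C to rt
Reagents that add atoms: none
Why: In this palladium-catalysed reductive desulfonylation of an allylic sulfone, ionisation gives a π-allyl complex over C10–C12 and hydride is delivered to the less substituted terminus C10, which should remove the sulfone and the C10 stereocentre without moving the C11=C12 bond or changing its E geometry, since syn/anti exchange would need a σ-complex at the tertiary C12.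

Compound list
1 | (1S,2S,4R)-1-methyl-4-(prop-1-en-2-yl)cyclohexane-1,2-diol [(1S,2S,4R)-limonene-1,2-diol] | CC(=C)[C@@H]1CC[C@](C)(O)[C@@H](O)C1 | starting material
2 | (3aS,5R,7aS)-2,2,7a-trimethyl-5-(prop-1-en-2-yl)hexahydro-1,3-benzodioxole | CC(=C)[C@@H]1CC[C@]2(C)OC(C)(C)O[C@H]2C1 | intermediate
3 | 1-bromo-3-methylbut-2-ene (prenyl bromide) | CC(C)=CCBr | starting material
4 | {2-[(3aS,5R,7aS)-2,2,7a-trimethylhexahydro-1,3-benzodioxol-5-yl]prop-2-en-1-yl}lithium | [Li]CC(=C)[C@@H]1CC[C@]2(C)OC(C)(C)O[C@H]2C1 | intermediate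
5 | (3aS,5R,7aS)-2,2,7a-trimethyl-5-(6-methylhepta-1,5-dien-2-yl)hexahydro-1,3-benzodioxole | CC(C)=CCCC(=C)[C@@H]1CC[C@]2(C)OC(C)(C)O[C@H]2C1 | intermediate
6 | (1S,2S,4R)-1-methyl-4-(6-methylhepta-1,5-dien-2-yl)cyclohexane-1,2-diol | CC(C)=CCCC(=C)[C@@H]1CC[C@](C)(O)[C@@H](O)C1 | intermediate
7 | (3R)-3-(6-methylhepta-1,5-dien-2-yl)-6-oxoheptanal | CC(C)=CCCC(=C)[C@@H](CC=O)CCC(C)=O | intermediate
8 | tert-butyl 5-bromopentanoate | CC(C)(C)OC(=O)CCCCBr | starting material
9 | [5-(tert-butoxy)-5-oxopentyl]triphenylphosphonium bromide | CC(C)(C)OC(=O)CCCC[P+](c1ccccc1)(c1ccccc1)c1ccccc1.[Br-] | intermediate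
10 | 1-[(tert-butyldimethylsilyl)oxy]propan-2-one | CC(=O)CO[Si](C)(C)C(C)(C)C | starting material
11 | tert-butyl 5-(triphenyl-λ5-phosphanylidene)pentanoate | CC(C)(C)OC(=O)CCCC=P(c1ccccc1)(c1ccccc1)c1ccccc1 | intermediate
12 | tert-butyl (5Z)-7-[(tert-butyldimethylsilyl)oxy]-6-methylhept-5-enoate | CC(C)(C)OC(=O)CCC/C=C(/C)CO[Si](C)(C)C(C)(C)C | intermediate
13 | tert-butyl (5Z)-7-[(tert-butyldimethylsilyl)oxy]-2-(diethoxyphosphanyl)-6-methylhept-5-enoate (racemic) | CCOP(OCC)C(CC/C=C(/C)CO[Si](C)(C)C(C)(C)C)C(=O)OC(C)(C)C | intermediate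
14 | tert-butyl (5Z)-7-[(tert-butyldimethylsilyl)oxy]-2-(diethoxyphosphoryl)-6-methylhept-5-enoate (racemic) | CCOP(=O)(OCC)C(CC/C=C(/C)CO[Si](C)(C)C(C)(C)C)C(=O)OC(C)(C)C | intermediate
15 | tert-butyl (2E,5R)-2-{(3Z)-5-[(tert-butyldimethylsilyl)oxy]-4-methylpent-3-en-1-yl}-5-(6-methylhepta-1,5-dien-2-yl)-8-oxonon-2-enoate | C=C(CCC=C(C)C)[C@@H](C/C=C(/C(=O)OC(C)(C)C)CC/C=C(/C)CO[Si](C)(C)C(C)(C)C)CCC(C)=O | intermediate
16 | triethyl phosphonoacetate [ethyl 2-(diethoxyphosphoryl)acetate] | CCOC(=O)CP(=O)(OCC)OCC | starting material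
17 | 1-tert-butyl 10-ethyl (2E,5R,8E)-2-{(3Z)-5-[(tert-butyldimethylsilyl)oxy]-4-methylpent-3-en-1-yl}-8-methyl-5-(6-methylhepta-1,5-dien-2-yl)deca-2,8-dienedioate | C=C(CCC=C(C)C)[C@@H](C/C=C(/C(=O)OC(C)(C)C)CC/C=C(/C)CO[Si](C)(C)C(C)(C)C)CC/C(C)=C/C(=O)OCC | intermediate
18 | tert-butyl (2E,5R,8E)-2-{(3Z)-5-[(tert-butyldimethylsilyl)oxy]-4-methylpent-3-en-1-yl}-10-hydroxy-8-methyl-5-(6-methylhepta-1,5-dien-2-yl)deca-2,8-dienoate | C=C(CCC=C(C)C)[C@@H](C/C=C(/C(=O)OC(C)(C)C)CC/C=C(/C)CO[Si](C)(C)C(C)(C)C)CC/C(C)=C/CO | intermediate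
19 | tert-butyl (2E,5R,8E)-2-{(3Z)-5-[(tert-butyldimethylsilyl)oxy]-4-methylpent-3-en-1-yl}-10-chloro-8-methyl-5-(6-methylhepta-1,5-dien-2-yl)deca-2,8-dienoate | C=C(CCC=C(C)C)[C@@H](C/C=C(/C(=O)OC(C)(C)C)CC/C=C(/C)CO[Si](C)(C)C(C)(C)C)CC/C(C)=C/CCl | intermediate
20 | tert-butyl (2E,5R,8E)-10-(benzenesulfonyl)-2-{(3Z)-5-[(tert-butyldimethylsilyl)oxy]-4-methylpent-3-en-1-yl}-8-methyl-5-(6-methylhepta-1,5-dien-2-yl)deca-2,8-dienoate | C=C(CCC=C(C)C)[C@@H](C/C=C(/C(=O)OC(C)(C)C)CC/C=C(/C)CO[Si](C)(C)C(C)(C)C)CC/C(C)=C/CS(=O)(=O)c1ccccc1 | intermediate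
21 | tert-butyl (2E,5R,8E)-10-(benzenesulfonyl)-2-[(3Z)-5-bromo-4-methylpent-3-en-1-yl]-8-methyl-5-(6-methylhepta-1,5-dien-2-yl)deca-2,8-dienoate | C=C(CCC=C(C)C)[C@@H](C/C=C(/C(=O)OC(C)(C)C)CC/C=C(/C)CBr)CC/C(C)=C/CS(=O)(=O)c1ccccc1 | intermediate
22 | tert-butyl (1R,3E,7Z,11E)-10-(benzenesulfonyl)-8,12-dimethyl-1-(6-methylhepta-1,5-dien-2-yl)cyclotetradeca-3,7,11-triene-4-carboxylate (C10 epimers; locants as in the numbering line) | C=C(CCC=C(C)C)[C@H]1C/C=C(/C(=O)OC(C)(C)C)CC/C=C(/C)CC(S(=O)(=O)c2ccccc2)/C=C(\C)CC1 | intermediate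
23 | [(1R,3E,7Z,11E)-10-(benzenesulfonyl)-8,12-dimethyl-1-(6-methylhepta-1,5-dien-2-yl)cyclotetradeca-3,7,11-trien-4-yl]methanol (C10 epimers) | C=C(CCC=C(C)C)[C@H]1C/C=C(/CO)CC/C=C(/C)CC(S(=O)(=O)c2ccccc2)/C=C(\C)CC1 | intermediate
24 | [(1R,3E,7Z,11E)-8,12-dimethyl-1-(6-methylhepta-1,5-dien-2-yl)cyclotetradeca-3,7,11-trien-4-yl]methanol (CNP0217603.1) | C=C(CCC=C(C)C)[C@H]1C/C=C(/CO)CC/C=C(/C)CC/C=C(\C)CC1 | target

Total step count: 14. Longest linear sequence: 11 steps (steps 1–3 then 7–14, or equally steps 4–6 then 7–14).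

Steps most likely to fail

Step 12. Intermolecular alkylation (oligomer formation) may outrun closure of the 14-membered ring, or the base may cause loss of HBr or deprotonate the enoate instead of the sulfone. The fallback changes the carbanion-stabilising group; it sets out from 18 and comes back at 22. The alcohol 18 would be converted with PhSSPh and n-Bu3P into the allylic phenyl sulfide F1, and the silyl ether exchanged for bromide with Ph3PBr2 to give the bromo sulfide F2. The ring would then be closed through the more nucleophilic sulfur-stabilised allyllithium (n-BuLi, DABCO, THF, −78 °C, high dilution; the hindered tert-butyl enoate is expected to survive), a known way to close 14-membered isoprenoid rings, giving the macrocyclic sulfide F3. Chemoselective oxidation at sulfur ((NH4)6Mo7O24 cat., H2O2, EtOH, 0 °C) would give 22.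

Step 8. The olefination of the methyl ketone may give too much of the (Z)-isomer, and it also makes step 9 depend on telling two esters apart. The fallback builds C11=C12 by syn-carbometalation of an alkyne; it sets out from 7 and comes back at 20.
- The aldehyde of 7 would be masked chemoselectively as the dimethyl acetal F4 (HC(OMe)3, MeOH, CeCl3·7H2O cat.).
- The methyl ketone would be converted into the enol phosphate F5 (LiN(i-Pr)2, ClP(O)(OEt)2, THF, −78 °C) and eliminated to the terminal alkyne F6 (LiN(i-Pr)2, −78 °C to rt).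
- Zirconium-catalysed methylalumination (Me3Al, Cp2ZrCl2 cat., CH2Cl2; then n-BuLi and (CH2O)n) would give the (E)-allylic alcohol F7 stereospecifically.
- The alcohol would be taken to the sulfone F8 as in step 10, and the acetal hydrolysed (PPTS, acetone–H2O) to the aldehyde F9.
- Olefination of F9 with 14 as in step 7 would give 20.

Step 2. Lithiation of the acetonide may be sluggish or unselective, and the allyllithium may attack prenyl bromide in the SN2′ sense or undergo halogen–metal exchange. The fallback functionalises the isopropenyl group electrophilically; it sets out from 2 and comes back at 5. Ene-type chlorination (Ca(OCl)2, solid CO2, CH2Cl2–H2O, 0 °C) would give the 2-substituted allylic chloride F10. Alkylation of lithiated prenyl phenyl sulfone (CC(C)=CCS(=O)(=O)c1ccccc1; n-BuLi, THF, −78 °C) with F10 would give the sulfone F11. Palladium-catalysed hydride desulfonylation (PdCl2(dppp) cat., LiBHEt3, THF) would then give 5 with the trisubstituted olefin in place.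

Further compounds
F1 | step 12 | tert-butyl (2E,5R,8E)-2-{(3Z)-5-[(tert-butyldimethylsilyl)oxy]-4-methylpent-3-en-1-yl}-8-methyl-5-(6-methylhepta-1,5-dien-2-yl)-10-(phenylsulfanyl)deca-2,8-dienoate | C=C(CCC=C(C)C)[C@@H](C/C=C(/C(=O)OC(C)(C)C)CC/C=C(/C)CO[Si](C)(C)C(C)(C)C)CC/C(C)=C/CSc1ccccc1
F2 | step 12 | tert-butyl (2E,5R,8E)-2-[(3Z)-5-bromo-4-methylpent-3-en-1-yl]-8-methyl-5-(6-methylhepta-1,5-dien-2-yl)-10-(phenylsulfanyl)deca-2,8-dienoate | C=C(CCC=C(C)C)[C@@H](C/C=C(/C(=O)OC(C)(C)C)CC/C=C(/C)CBr)CC/C(C)=C/CSc1ccccc1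
F3 | step 12 | tert-butyl (1R,3E,7Z,11E)-8,12-dimethyl-1-(6-methylhepta-1,5-dien-2-yl)-10-(phenylsulfanyl)cyclotetradeca-3,7,11-triene-4-carboxylate (C10 epimers) | C=C(CCC=C(C)C)[C@H]1C/C=C(/C(=O)OC(C)(C)C)CC/C=C(/C)CC(Sc2ccccc2)/C=C(\C)CC1
F4 | step 8 | (5R)-7,7-dimethoxy-5-(6-methylhepta-1,5-dien-2-yl)heptan-2-one | CC(C)=CCCC(=C)[C@@H](CC(OC)OC)CCC(C)=O
F5 | step 8 | diethyl (5R)-7,7-dimethoxy-5-(6-methylhepta-1,5-dien-2-yl)hept-1-en-2-yl phosphate | CC(C)=CCCC(=C)[C@@H](CC(OC)OC)CCC(=C)OP(=O)(OCC)OCC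
F6 | step 8 | (5R)-7,7-dimethoxy-5-(6-methylhepta-1,5-dien-2-yl)hept-1-yne | CC(C)=CCCC(=C)[C@@H](CC(OC)OC)CCC#C
F7 | step 8 | (2E,6R)-8,8-dimethoxy-3-methyl-6-(6-methylhepta-1,5-dien-2-yl)oct-2-en-1-ol | CC(C)=CCCC(=C)[C@@H](CC(OC)OC)CC/C(C)=C/CO
F8 | step 8 | {[(2E,6R)-8,8-dimethoxy-3-methyl-6-(6-methylhepta-1,5-dien-2-yl)oct-2-en-1-yl]sulfonyl}benzene | CC(C)=CCCC(=C)[C@@H](CC(OC)OC)CC/C(C)=C/CS(=O)(=O)c1ccccc1
F9 | step 8 | (3R,6E)-8-(benzenesulfonyl)-6-methyl-3-(6-methylhepta-1,5-dien-2-yl)oct-6-enal | CC(C)=CCCC(=C)[C@@H](CC=O)CC/C(C)=C/CS(=O)(=O)c1ccccc1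
F10 | step 2 | (3aS,5R,7aS)-5-(3-chloroprop-1-en-2-yl)-2,2,7a-trimethylhexahydro-1,3-benzodioxole | ClCC(=C)[C@@H]1CC[C@]2(C)OC(C)(C)O[C@H]2C1
F11 | step 2 | (3aS,5R,7aS)-5-[4-(benzenesulfonyl)-6-methylhepta-1,5-dien-2-yl]-2,2,7a-trimethylhexahydro-1,3-benzodioxole (epimers at the sulfone carbon) | CC(C)=CC(S(=O)(=O)c3ccccc3)CC(=C)[C@@H]1CC[C@]2(C)OC(C)(C)O[C@H]2C1
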